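At 20.0 h, the last reading of the blue run, which is the flask asked about, the complex with four exchanged stands at 15.4% and the starting complex at 71.5%. The 13.1% missing from the balance is counted here as once exchanged, so the leaving ligand is reckoned at 1.75 of its own charge.

| setting | blue | flask |
|---|---|---|
| starting complex | 0.33 M | 0.33 M |
| leaving ligand | 0.33 M | 0.330 M |
| gas | 80 mM (held) | 80 mM (held) |
| remark | the very flask that is asked about, followed so far |  |
| time |  | 2.0 d |

blue run (percent of the starting complex charged)

| time / h | starting complex / % | complex with four exchanged / % |
|---|---|---|
| 1.50 | 79.9 | 1.4 |
| 5.00 | 76.6 | 5.9 |
| 8.00 | 74.6 | 9.7 |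
| 15.0 | 76.0 | 12.4 |
| 20.0 | 71.5 | 15.4 |

(standard deviation of a reading: 1 percentage point)

- part of the starting complex gone at 2.0 d
- the complex with four exchanged standing at 2.0 d, as a percentage of the starting complex charged
- the complex with one exchanged standing at 2.0 d, as a percentage of the starting complex charged

With the gas held, the exchange is taken to come to rest at a fixed stopping quotient, the reaction quotient of the whole exchange with the gas side left out: the fraction with four exchanged over the fraction of starting complex, times the leaving-ligand fraction to the power 4. Read from the last time point, with the scatter of that reading, it is 2.01.

One extreme is a flask already at rest, which stays at 15.4%. The other returns nothing and keeps the pace of the first 8.00 h, reaching 58.2% in 2.0 d. The later pace gives 22.8% over that time, less than the early one, and a further 5 percentage points of four-exchanged complex, taken from the starting complex, lifts the quotient to 4.41, about twice the value read. The reckoning here therefore commits to the neighbourhood of the lower extreme, near 15.4% of four-exchanged complex within a scatter of 1 point.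

The forecast stands higher on the complex with four exchanged, with 36% of the starting complex gone, 27% of the complex with four exchanged and 9% of the complex with one exchanged, on a slowing rate “which suggests some ligand inhibition”.

The flask gives 27.9% of the starting complex gone, 15.0% of the complex with four exchanged and 8.62% of the complex with one exchanged, and at 20.0 d the four-exchanged complex in this flask still reads 15.0%. The quotient of this flask at 2.00 d is 2.11, while the forecast's numbers correspond to 9.35.

    starting complex + incoming ligand ⇌ leaving ligand + complex with one exchanged (K = 4.00, k = 0.0290 M⁻¹ s⁻¹)
    complex with one exchanged + incoming ligand ⇌ leaving ligand + complex with two exchanged (K = 11.0, k = 0.00970 M⁻¹ s⁻¹)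
    complex with two exchanged + incoming ligand ⇌ leaving ligand + complex with three exchanged (K = 17.0, k = 0.0130 M⁻¹ s⁻¹)
    complex with three exchanged + incoming ligand ⇌ leaving ligand + complex with four exchanged (K = 350, k = 0.0260 M⁻¹ s⁻¹)
    gas ⇌ incoming ligand, rate k5*(csat - [incoming ligand]) (kL = 0.00310 s⁻¹)
    incoming ligand → decomposed reagent (k = 0.0110 s⁻¹)

In a neighbour flask with 0.083 M of starting complex and all else the same, a trial 33.3% of four-exchanged complex puts the leaving ligand at 1.37 of its own charge, and the quotient 2.01 with the same missing share returns 31.6% of four-exchanged complex. The computed four-exchanged complex of that neighbour flask is 31.3%.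

The readings come from a simulation from invented constants, and the scatter is random.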